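**Strategy.** The key step exploits the 1,5-relationship between the 19-carboxyl carbon on C4 and C1 of ring A (C19–C4–C3–C2–C1, labdane numbering): with a C1=C2 double bond the target is a γ,δ-unsaturated acid. Its precursor is therefore a trans-fused δ-lactone on ring B (oxygen joining C19 to C1 across C4–C5–C10) carrying a vinyl group (C2=C3) at C1. Ireland–Claisen rearrangement of the lactone silyl ketene acetal forms C3–C4, closes ring A, sets quaternary C4 with the axial acid, and unveils the carboxyl. The lactone comes from 2-methylcyclohexenone by asymmetric Mukaiyama–Michael addition and boron aldol with acrolein; the side chain is coupled last.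

Key step: step 5

Remarks: labdane numbering (C17 = 8-methyl, C18 = 4α-methyl, C19 = carboxyl carbon, C20 = 10β-methyl) is used for the atoms of all intermediates. Compounds 2 and 15 are taken as catalogue compounds. The C4 epimers of 3–10 and the C8 epimers of 9 converge later and are not separated.

Step 1
Reactants: 1 2-methylcyclohex-2-en-1-one; 2 (E)-1-methoxy-1-(trimethylsilyloxy)prop-1-ene
Product: 3 methyl 2-[(1S)-2-methyl-3-(trimethylsilyloxy)cyclohex-2-en-1-yl]propanoate
Conditions: (S)-3,3-diphenyl-1-(o-tolyl)tetrahydro-1H,3H-pyrrolo[1,2-c][1,3,2]oxazaborole protonated with HN(SO2CF3)2 (20 mol %), Ph3PO (25 mol %), PhMe, −20 °C; non-aqueous work-up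
Reagents that add atoms: none
Why: Catalytic enantioselective Mukaiyama–Michael addition, in which the chiral oxazaborolidinium ion activates the enone and shields one face of C5 so that C5 is set by catalyst control (the mirror-image catalyst is taken should the facial sense prove opposite), while silyl transfer releases the regiodefined C9=C10 silyl enol ether.

Step 2
Reactants: 3 methyl 2-[(1S)-2-methyl-3-(trimethylsilyloxy)cyclohex-2-en-1-yl]propanoate; 4 acrolein
Product: 8 (1R,4aS,8aR)-1-ethenyl-4,8a-dimethylhexahydro-1H-isochromene-3,8-dione (trans-fused keto lactone; vinyl axial), via dibutylboron enolate 5 (not isolated), via boron aldolate 6 (not isolated), via hydroxy keto ester 7 (not isolated)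
Conditions: n-Bu2BOTf, CH2Cl2, 0 °C to rt; 4, −78 °C; pH 7 phosphate buffer, MeOH, H2O2, 0 °C; then camphorsulfonic acid (cat.), PhMe, 50 °C
Reagents that add atoms: none
Why: Silicon-to-boron exchange gives the boron enolate without touching the ester, and a closed Zimmerman–Traxler boron aldol addition to acrolein occurs anti to the pseudoaxial C5 side chain (quaternary C10, with C1 trans to C4 on ring B) with the vinyl group equatorial in the chair (C1, OH syn to the 10-methyl), so that acid-catalysed lactonisation gives the trans-fused δ-lactone in which the vinyl group is axial and anti to the 10-methyl.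

Step 3
Reactants: 8 (1R,4aS,8aR)-1-ethenyl-4,8a-dimethylhexahydro-1H-isochromene-3,8-dione
Product: 9 (1R,4aS,8aR)-1-ethenyl-4,7,8a-trimethylhexahydro-1H-isochromene-3,8-dione
Conditions: LiN(iPr)2 (1.05 equiv), THF, −78 °C; MeI, −78 to −20 °C
Reagents that add atoms: iodomethane CI
Why: Kinetic enolate alkylation, in which the ketone can enolise only toward C8 (C10 is quaternary) and is far more acidic than the lactone, so one equivalent of base and MeI install C17; the new C8 centre is uncontrolled and becomes sp2 in step 4.

Step 4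
Reactants: 9 (1R,4aS,8aR)-1-ethenyl-4,7,8a-trimethylhexahydro-1H-isochromene-3,8-dione
Product: 10 (1R,4aS,8aR)-1-ethenyl-4,7,8a-trimethyl-3-oxo-3,4,4a,5,6,8a-hexahydro-1H-isochromen-8-yl trifluoromethanesulfonate
Conditions: KN(SiMe3)2 (1.1 equiv), THF, −78 °C; PhNTf2, −78 to 0 °C
Reagents that add atoms: N-phenylbis(trifluoromethanesulfonimide) O=S(=O)(N(c1ccccc1)S(=O)(=O)C(F)(F)F)C(F)(F)F
Why: Enol triflate formation by O-sulfonylation of the tetrasubstituted potassium enolate fixes the C8=C9 double bond regiospecifically and removes the only other enolisable carbonyl before step 5; no new stereocentre.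

Step 5
Reactants: 10 (1R,4aS,8aR)-1-ethenyl-4,7,8a-trimethyl-3-oxo-3,4,4a,5,6,8a-hexahydro-1H-isochromen-8-yl trifluoromethanesulfonate
Product: 13 (1S,4aS,8aR)-1,4a,6-trimethyl-5-(trifluoromethylsulfonyloxy)-1,2,4a,7,8,8a-hexahydronaphthalene-1-carboxylic acid, via silyl ketene acetal 11 (not isolated), via trimethylsilyl ester 12 (not isolated)
Conditions: LiN(iPr)2, Me3SiCl–Et3N, THF, −78 °C; then PhMe, 100 °C; 1 M HCl, rt
Reagents that add atoms: none
Why: Deprotonation at C4 (the only acidic C–H once the ketone is an enol triflate) and O-silylation give the cyclic silyl ketene acetal 11, an allyl vinyl ether C3=C2–C1–O–C19=C4 whose ends are tied by the C4–C5–C10–C1 bridge, and heating brings about a concerted suprafacial [3,3] shift that forms C3–C4 as C1–O breaks, leaving silyl ester 12, which is hydrolysed to acid 13. The closest known reaction type is the Ireland–Claisen rearrangement in its lactone-enolate, ring-forming variant (silyl ketene acetals of 6-vinyl δ-lactones giving cyclohex-3-enecarboxylic acids). Ring A closes as a six-membered carbocycle in exchange for the six-membered lactone through a boat-like array, formally an intramolecular syn SN2' attack of the enolate carbon on the allylic ester (6-endo with respect to the resulting C1=C2 bond). The only new stereocentre, quaternary C4, is controlled by C1: the vinyl group is axial on the α face of the trans-fused lactone (anti to the 10β-methyl), so C3 can bond only to the α face of C4 and the former lactone carbonyl C19 is left axial and β, cis to C20, while C1 becomes sp2. The step needs O- over C-silylation and rearrangement before decomposition; the tertiary enolate carbon favours O-silylation, the loose transition state keeps C1 and C4 about 3 Å apart, a distance the gauche C10–C5 bridge of the trans-fused half-chair spans, and any equatorial-vinyl C1 epimer cannot reach C4 and so cannot give the C4 epimer.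

Step 6
Reactants: 13 (1S,4aS,8aR)-1,4a,6-trimethyl-5-(trifluoromethylsulfonyloxy)-1,2,4a,7,8,8a-hexahydronaphthalene-1-carboxylic acid
Product: 14 (1S,4aS,8aR)-1,4a,6-trimethyl-5-(trifluoromethylsulfonyloxy)-1,2,3,4,4a,7,8,8a-octahydronaphthalene-1-carboxylic acid
Conditions: 2-nitrobenzenesulfonylhydrazide (excess), Et3N, CH2Cl2, rt
Reagents that add atoms: none
Why: Diimide reduction (concerted syn transfer of two hydrogens) saturates the cis-disubstituted C1=C2 bond and leaves the tetrasubstituted enol triflate untouched; no new stereocentre.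

Step 7
Reactants: 15 (2E)-4-acetoxy-2-methylbut-2-enal
Product: 16 (2E)-3-methylpenta-2,4-dien-1-yl acetate
Conditions: Ph3PCH3Br, KN(SiMe3)2, THF, 0 °C; then 15, −78 to 0 °C
Reagents that add atoms: methyltriphenylphosphonium bromide C[P+](c1ccccc1)(c1ccccc1)c1ccccc1.[Br-]
Why: Wittig methylenation with the non-stabilised ylide at low temperature converts the aldehyde into the terminal vinyl group without touching the E trisubstituted alkene or the acetate; no stereocentre.

Step 8
Reactants: 14 (1S,4aS,8aR)-1,4a,6-trimethyl-5-(trifluoromethylsulfonyloxy)-1,2,3,4,4a,7,8,8a-octahydronaphthalene-1-carboxylic acid; 16 (2E)-3-methylpenta-2,4-dien-1-yl acetate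
Product: 18 15-acetoxylabda-8,13E-dien-19-oic acid (target), via alkyl-9-BBN 17 (not isolated)
Conditions: 16, 9-BBN-H, THF, 0 °C to rt; then 14, Pd(dppf)Cl2 (10 mol %), AsPh3, Cs2CO3, DMF–THF–H2O, 45 °C; aq. citric acid
Reagents that add atoms: none
Why: Anti-Markovnikov hydroboration of the monosubstituted terminus of the diene followed by B-alkyl Suzuki–Miyaura coupling with the enol triflate forms C9–C11 with both alkene positions and geometries retained, the acid being carried as its carboxylate; the coupling is placed after step 5 because the allylic lactone of 10 would ionise on zerovalent palladium.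

**Compound list**

1 | 2-methylcyclohex-2-en-1-one | CC1=CCCCC1=O | starting material
2 | (E)-1-methoxy-1-(trimethylsilyloxy)prop-1-ene | C/C=C(\OC)O[Si](C)(C)C | starting material
3 | methyl 2-[(1S)-2-methyl-3-(trimethylsilyloxy)cyclohex-2-en-1-yl]propanoate (epimers at C2 of the propanoate) | COC(=O)C(C)[C@@H]1CCCC(O[Si](C)(C)C)=C1C | intermediate
4 | acrolein (prop-2-enal) | C=CC=O | starting material
5 | dibutylboron enolate: methyl 2-[(1S)-3-(dibutylboranyloxy)-2-methylcyclohex-2-en-1-yl]propanoate | CCCCB(CCCC)OC1=C(C)[C@@H](CCC1)C(C)C(=O)OC | intermediate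
6 | boron aldolate: O-dibutylboranyl derivative of 7 | C=C[C@@H](OB(CCCC)CCCC)[C@]1(C)C(=O)CCC[C@H]1C(C)C(=O)OC | intermediate
7 | methyl 2-[(1S,2R)-2-[(1R)-1-hydroxyprop-2-en-1-yl]-2-methyl-3-oxocyclohexyl]propanoate | C=C[C@@H](O)[C@]1(C)C(=O)CCC[C@H]1C(C)C(=O)OC | intermediate
8 | (1R,4aS,8aR)-1-ethenyl-4,8a-dimethylhexahydro-1H-isochromene-3,8-dione (trans-fused; 1-vinyl axial, anti to the 8a-methyl; C4 epimers) | C=C[C@H]1OC(=O)C(C)[C@@H]2CCCC(=O)[C@@]12C | intermediate
9 | (1R,4aS,8aR)-1-ethenyl-4,7,8a-trimethylhexahydro-1H-isochromene-3,8-dione (C4 and C7 epimers) | C=C[C@H]1OC(=O)C(C)[C@@H]2CCC(C)C(=O)[C@@]12C | intermediate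
10 | (1R,4aS,8aR)-1-ethenyl-4,7,8a-trimethyl-3-oxo-3,4,4a,5,6,8a-hexahydro-1H-isochromen-8-yl trifluoromethanesulfonate (C4 epimers) | C=C[C@H]1OC(=O)C(C)[C@@H]2CCC(C)=C(OS(=O)(=O)C(F)(F)F)[C@@]12C | intermediate
11 | trimethylsilyl ketene acetal of 10 (C3=C4 of the isochromene, 3-trimethylsilyloxy) | C=C[C@H]1OC(O[Si](C)(C)C)=C(C)[C@@H]2CCC(C)=C(OS(=O)(=O)C(F)(F)F)[C@@]12C | intermediate
12 | trimethylsilyl ester of 13 | O=S(=O)(OC1=C(C)CC[C@H]2[C@@](C)(C(=O)O[Si](C)(C)C)CC=C[C@]12C)C(F)(F)F | intermediate
13 | (1S,4aS,8aR)-1,4a,6-trimethyl-5-(trifluoromethylsulfonyloxy)-1,2,4a,7,8,8a-hexahydronaphthalene-1-carboxylic acid (4β-CO2H, 5α-H, 10β-CH3, C1=C2 in labdane numbering) | O=S(=O)(OC1=C(C)CC[C@H]2[C@@](C)(C(=O)O)CC=C[C@]12C)C(F)(F)F | intermediate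
14 | (1S,4aS,8aR)-1,4a,6-trimethyl-5-(trifluoromethylsulfonyloxy)-1,2,3,4,4a,7,8,8a-octahydronaphthalene-1-carboxylic acid | O=S(=O)(OC1=C(C)CC[C@H]2[C@@](C)(C(=O)O)CCC[C@]12C)C(F)(F)F | intermediate
15 | (2E)-4-acetoxy-2-methylbut-2-enal | CC(=O)OC/C=C(\C)C=O | starting material
16 | (2E)-3-methylpenta-2,4-dien-1-yl acetate | CC(=O)OC/C=C(\C)C=C | intermediate
17 | 9-[(3E)-5-acetoxy-3-methylpent-3-en-1-yl]-9-borabicyclo[3.3.1]nonane | CC(=O)OC/C=C(\C)CCB1C2CCCC1CCC2 | intermediate
18 | (1S,4aS,8aR)-5-[(3E)-5-acetoxy-3-methylpent-3-en-1-yl]-1,4a,6-trimethyl-1,2,3,4,4a,7,8,8a-octahydronaphthalene-1-carboxylic acid (15-acetoxylabda-8,13E-dien-19-oic acid) | CC(=O)OC/C=C(\C)CCC1=C(C)CC[C@H]2[C@@](C)(C(=O)O)CCC[C@]12C | target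

**Step count.** Total: 8 steps. Longest linear sequence: 7 steps (steps 1–6, then 8; step 7 is the side branch).

**Steps most likely to fail**

1. Step 5 (key rearrangement). The trans-fused silyl ketene acetal may not reach the boat-like [3,3] array before C-silylation or thermal decomposition take over.

2. Step 8 (side-chain coupling). Oxidative addition and transmetalation at the tetrasubstituted triflate next to quaternary C10 are slow, so protodeboronation or β-hydride elimination of the alkylborane and hydrolysis of the allylic acetate by aqueous base may win. The fallback uses an organozinc without aqueous base and sets out from 17 and 14. Oxidation of 17 (NaBO3, THF–H2O) gives (2E)-5-hydroxy-3-methylpent-2-en-1-yl acetate F1. I2/PPh3/imidazole gives (2E)-5-iodo-3-methylpent-2-en-1-yl acetate F2, and Zn dust with LiCl in THF gives [(3E)-5-acetoxy-3-methylpent-3-en-1-yl]zinc iodide F3. Negishi coupling of F3 with the sodium salt of 14 (NaH; Pd(OAc)2, SPhos, THF–NMP, 50 °C) returns to the route at 18.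

3. Step 1 (asymmetric conjugate addition). Facial selectivity may be poor, because achiral silyl-cation catalysis competes with the chiral boron Lewis acid on the less reactive α-methyl enone. The fallback sets out from 1. Catalytic asymmetric Michael addition of dimethyl methylmalonate under the heterobimetallic complex LiAl[(R)-1,1'-binaphthalene-2,2'-diolate]2 in THF (ligand antipode chosen for the required sense) should give dimethyl 2-methyl-2-[(1R)-2-methyl-3-oxocyclohexyl]propanedioate F4; it has the same spatial arrangement at C5 as 3, and only the descriptor changes. Krapcho demethoxycarbonylation (LiCl, wet DMSO, 160 °C) gives methyl 2-[(1R)-2-methyl-3-oxocyclohexyl]propanoate F5. Thermodynamic silylation (Me3SiCl, NaI, Et3N, MeCN) gives the more substituted silyl enol ether and the route is rejoined at 3.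

Further compounds
F1 | step 8 | (2E)-5-hydroxy-3-methylpent-2-en-1-yl acetate | CC(=O)OC/C=C(\C)CCO
F2 | step 8 | (2E)-5-iodo-3-methylpent-2-en-1-yl acetate | CC(=O)OC/C=C(\C)CCI
F3 | step 8 | [(3E)-5-acetoxy-3-methylpent-3-en-1-yl]zinc iodide | CC(=O)OC/C=C(\C)CC[Zn]I
F4 | step 1 | dimethyl 2-methyl-2-[(1R)-2-methyl-3-oxocyclohexyl]propanedioate | COC(=O)C(C)(C(=O)OC)[C@@H]1CCCC(=O)C1C
F5 | step 1 | methyl 2-[(1R)-2-methyl-3-oxocyclohexyl]propanoate | COC(=O)C(C)[C@@H]1CCCC(=O)C1C
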